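The carbocycle of the isochromenone (C4a, C5, C6, C7, C8, C8a), C4 and the C7 methyl are the eight carbons of a p-xyloquinone, and the trans-7,8-diol is a cis-oxirane on C7=C8 opened by water at C8. The route therefore rests on one enantioselective nucleophilic epoxidation of the flat, achiral monoketal 3 (C6 ketone, C8a dimethyl ketal). In a single operation this forms C8–O and C7–O, closes the oxirane and sets both ring stereocentres. C1 is then added to C8a by methoxymethylenation, the C4 methyl is acylated by the separately made side-chain ester 27, the pyran closes, and hydrolysis delivers the diol.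

Key step: step 2

Numbering: the isochromene numbering of the target (O2, C1, C3–C8a; side chain C1'–C3'; oxolane O1''–C5'') is used for all intermediates.
Assumption: the sense of induction of the cinchonidinium salt (step 2) and (S)-TRIP (step 13) is assigned by analogy with close substrates; the pseudo-enantiomeric or mirror-image catalyst would be taken if a sense proves opposite. Step 9 is written for the amino alcohol enantiomer that gives 15.

Step 1
Reactants: 1 2,5-dimethylphenol
Product: 3 4,4-dimethoxy-2,5-dimethylcyclohexa-2,5-dien-1-one, via 4-methoxy-2,5-dimethylphenol 2 (not isolated)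
Conditions: PhI(OAc)2 (2.2 equiv), MeOH, 0 °C to rt
Reagents that add atoms: methanol, CO
Why: Double oxidative dearomatisation with a hypervalent iodine reagent: methanol attacks the free para carbon of the aryloxy-iodane, the dienone tautomerises to phenol 2, and a second oxidation traps a second methanol at the same carbon, so one flask replaces the longer passage through the hydroquinone monoether.

Step 2
Reactants: 3 4,4-dimethoxy-2,5-dimethylcyclohexa-2,5-dien-1-one; 4 tert-butyl hydroperoxide
Product: 5 (2S,3R)-2,3-epoxy-4,4-dimethoxy-2,5-dimethylcyclohex-5-en-1-one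
Conditions: t-BuOOH (anhydrous, toluene), N-benzylcinchonidinium chloride (10 mol %), aq NaOH, toluene, 0 °C to rt; recrystallisation
Reagents that add atoms: tert-butyl hydroperoxide, CC(C)(C)OO
Why: The tert-butylperoxide anion, carried into toluene as a tight ion pair with the chiral ammonium cation, adds conjugatively to C8, and the resulting C6 enolate attacks the proximal peroxide oxygen through C7 and expels tert-butoxide. This is an asymmetric Weitz–Scheffer epoxidation under phase transfer, a reaction type established for quinone monoketals and for 2-methyl-1,4-naphthoquinone. The oxirane closes in 3-exo-tet mode. The cation decides which enantiotopic face of the planar dienone receives the peroxide and so fixes C8, and C7 follows because the closure can only occur on the same face, which gives the cis-fused (2S,3R) oxirane. The step needs site selectivity between two enone bonds, and the substrate secures it because C8 carries hydrogen whereas the other β carbon, C4a, is fully substituted. The ketal at C8a prevents tautomerisation to a phenol and removes the second carbonyl that would compete as acceptor.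

Step 3
Reactants: 5 (2S,3R)-2,3-epoxy-4,4-dimethoxy-2,5-dimethylcyclohex-5-en-1-one
Product: 6 2,3-epoxy-4,4-dimethoxy-2,5-dimethylcyclohex-5-en-1-ol (oxirane as in 5, carbinol C6 as an inconsequential epimer mixture)
Conditions: NaBH4, CeCl3·7H2O, MeOH, −78 to −20 °C
Reagents that add atoms: none
Why: Luche reduction delivers hydride 1,2 to the only carbonyl and spares oxirane and ketal, and the new C6 carbinol centre is irrelevant because step 8 erases it.

Step 4
Reactants: 6 epoxy alcohol
Product: 7 tert-butyldimethylsilyl ether of 6
Conditions: TBSCl, imidazole, DMAP (cat.), DMF, rt to 40 °C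
Reagents that add atoms: tert-butyldimethylsilyl chloride, CC(C)(C)[Si](C)(C)Cl
Why: Standard imidazole-promoted silylation of a secondary alcohol masks C6 for the acidic and strongly basic steps that follow, without touching ketal or oxirane.

Step 5
Reactants: 7 silyl ether ketal
Product: 8 4-(tert-butyldimethylsilyloxy)-5,6-epoxy-2,5-dimethylcyclohex-2-en-1-one (C8a ketone; oxirane as in 5)
Conditions: PPTS (cat.), acetone–H2O, rt
Reagents that add atoms: water, O
Why: Mild acid-catalysed ketal hydrolysis works because the C8a ketal is allylic and ionises easily while the TBS ether and the oxirane tolerate PPTS, so C8a becomes the only carbonyl in the molecule.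

Step 6
Reactants: 8 epoxy enone; 9 (methoxymethyl)triphenylphosphonium chloride
Product: 10 methoxymethylidene diene (C8a=O of 8 replaced by C8a=C1H–OMe, E/Z mixture)
Conditions: 9, NaN(SiMe3)2, THF, −78 to 0 °C; chromatography on Et3N-deactivated silica
Reagents that add atoms: (methoxymethyl)triphenylphosphonium chloride, COC[P+](c1ccccc1)(c1ccccc1)c1ccccc1.[Cl-]
Why: Wittig olefination with the non-stabilised methoxymethylidene ylide adds 1,2 to the single ketone and brings in C1 at the aldehyde oxidation level, and the E/Z mixture is harmless because the methoxy group is later displaced by addition–elimination.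

Step 7
Reactants: 10 methoxymethylidene diene
Product: 11 C6 alcohol of 10
Conditions: Bu4NF, THF, 0 °C
Reagents that add atoms: none
Why: Fluoride cleaves the Si–O bond under basic conditions, which the acid-labile dienol ether and the vinyl oxirane tolerate.

Step 8
Reactants: 11 dienyl alcohol
Product: 12 (2S,3S)-2,3-epoxy-4-(methoxymethylidene)-2,5-dimethylcyclohex-5-en-1-one (E/Z mixture at C8a=C1)
Conditions: Dess–Martin periodinane, pyridine, CH2Cl2, 0 °C
Reagents that add atoms: none
Why: Buffered Dess–Martin oxidation of the allylic C6 alcohol restores the ketone, turns the labile dienol ether into a stabilised push–pull dienone and removes the provisional C6 centre.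

Step 9
Reactants: 13 methyl pyruvate; 14 propyne
Product: 15 methyl (2S)-2-hydroxy-2-methylpent-3-ynoate
Conditions: Zn(OTf)2 (20 mol %), threo-3-(tert-butyldimethylsilyloxy)-2-(dimethylamino)-1-(4-nitrophenyl)propan-1-ol (22 mol %, enantiomer chosen for (2S)-15), Et3N (30 mol %), toluene, sealed vessel, 70 °C
Reagents that add atoms: none
Why: Addition of an in situ zinc acetylide to an α-keto ester under a chiral amino alcohol ligand is a known catalytic asymmetric alkynylation in which the ligand-bound zinc selects one face of the chelated pyruvate ketone and so sets C1' as S.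

Step 10
Reactants: 15 propargylic alcohol
Product: 16 methyl (2S)-2-methyl-2-(triethylsilyloxy)pent-3-ynoate
Conditions: TESOTf, 2,6-lutidine, CH2Cl2, 0 °C
Reagents that add atoms: triethylsilyl triflate, CC[Si](CC)(CC)OS(=O)(=O)C(F)(F)F
Why: A silyl triflate with a hindered pyridine base silylates even tertiary alcohols, which removes the hydroxyl that could redirect the hydrometalation and protects C1'–O in the enolate chemistry of step 16.

Step 11
Reactants: 16 silyloxy alkyne
Product: 18 methyl (2S,3E)-4-iodo-2-methyl-2-(triethylsilyloxy)pent-3-enoate, via alkenylzirconocene 17 (not isolated)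
Conditions: Cp2Zr(H)Cl, THF, rt to 40 °C; then I2, 0 °C
Reagents that add atoms: iodine, II
Why: Hydrozirconation is a syn addition that places zirconium on the less hindered alkyne carbon, here C3' next to methyl and away from quaternary C1', and iodinolysis with retention fixes the E geometry of C2'=C3', the shielded ester reacting more slowly than the alkyne.

Step 12
Reactants: 18 alkenyl iodide; 19 carbon monoxide
Product: 20 methyl (2S,3E)-2,4-dimethyl-5-oxo-2-(triethylsilyloxy)pent-3-enoate
Conditions: Pd(PPh3)4 (5 mol %), CO (3 atm), Bu3SnH (slow addition), THF, 50 °C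
Reagents that add atoms: carbon monoxide, [C-]#[O+]
Why: Reductive carbonylation of an alkenyl iodide under zerovalent palladium (oxidative addition, CO insertion, hydride transfer from tin) keeps the alkene geometry, tolerates ester and silyl ether, and adds C2'' as the aldehyde.

Step 13
Reactants: 20 enal; 21 (E)-crotylboronic acid pinacol ester
Product: 23 methyl (2S,3E,5S,6S)-5-hydroxy-2,4,6-trimethyl-2-(triethylsilyloxy)octa-3,7-dienoate, via pinacol borate ester 22 (not isolated)
Conditions: 21, (S)-TRIP [(S)-3,3'-bis(2,4,6-triisopropylphenyl)-1,1'-binaphthyl-2,2'-diyl hydrogen phosphate] (5 mol %), toluene, −30 °C; aqueous work-up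
Reagents that add atoms: (E)-crotylboronic acid pinacol ester, C/C=C/CB1OC(C)(C)C(C)(C)O1
Why: Chiral phosphoric acid-catalysed crotylboration passes through a closed chair transition state in which the E-crotyl geometry becomes the anti relationship and the catalyst selects the aldehyde face, so C2'' and C3'' are both set as S, and any adduct of the minor C1' antipode becomes a separable diastereomer.

Step 14
Reactants: 23 homoallylic alcohol
Product: 25 methyl (2S,3E,5S,6S)-5,8-dihydroxy-2,4,6-trimethyl-2-(triethylsilyloxy)oct-3-enoate, via bis-boryl adduct 24 (not isolated)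
Conditions: 9-BBN (2.5 equiv), THF, 0 °C to rt; then H2O2, aq NaOH, 0 °C
Reagents that add atoms: hydrogen peroxide, OO
Why: Hydroboration–oxidation with bulky 9-BBN attacks only the monosubstituted alkene at its terminus and leaves the trisubstituted C2'=C3' bond, giving the primary alcohol at C5'' without touching a stereocentre.

Step 15
Reactants: 25 1,4-diol
Product: 27 methyl (2S,3E)-2-methyl-4-[(2S,3S)-3-methyloxolan-2-yl]-2-(triethylsilyloxy)pent-3-enoate, via primary tosylate 26 (not isolated)
Conditions: TsCl (1.1 equiv), Et3N, DMAP (cat.), CH2Cl2, 0 to 40 °C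
Reagents that add atoms: none
Why: Selective sulfonylation of the primary alcohol and 5-exo-tet Williamson closure by the C2'' hydroxyl form the oxolane with retention at C2'', because only the C5''–O bond is exchanged, so the anti diol gives the trans-2,3-disubstituted ring.

Step 16
Reactants: 12 (2S,3S)-2,3-epoxy-4-(methoxymethylidene)-2,5-dimethylcyclohex-5-en-1-one; 27 side-chain methyl ester
Product: 30 (7S,8S)-7,8-epoxy-7-methyl-3-{(2S,3E)-4-[(2S,3S)-3-methyloxolan-2-yl]-2-(triethylsilyloxy)pent-3-en-2-yl}-7,8-dihydro-6H-isochromen-6-one, via lithium trienolate 28 (not isolated), via open-chain diketone 29 (not isolated)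
Conditions: LiN(SiMe3)2 (2.2 equiv), THF, −78 °C; 27, −78 to 0 °C; AcOH quench; then PPTS (cat.), 4 Å MS, CH2Cl2, rt
Reagents that add atoms: none
Why: Proposed new method: the C4 methyl holds the only acidic protons of 12 (C7 is quaternary, C8–H sits on the oxirane), so LiN(SiMe3)2 gives the cross-conjugated trienolate 28, which should attack the ester carbonyl of 27 through its exposed exocyclic CH2 (C4) rather than through ring carbon C5, whose two faces are screened by the oxirane oxygen and the C7 methyl against a neopentyl-type electrophile; the second equivalent of base stores 29 as its vinylogous diketonate, and after neutralisation the C3 enol oxygen adds to C1 (6-endo-trig) and methanol leaves, which closes the pyran without touching C7, C8, C1', C2'' or C3''; the closest known reaction types are the vinylogous Claisen condensation (γ-acylation of the lithium dienolates of 2-methyl-4-pyranones and 6-methyl-1,3-dioxin-4-ones) and the acylation–cyclisation of 4-methoxybut-3-en-2-one enolates to 4-pyranones, neither of which has been shown on a 4-alkylidene-3-methylcyclohexenone.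

Step 17
Reactants: 30 epoxy isochromenone silyl ether
Product: 31 (7S,8R)-7,8-dihydroxy-3-{(2S,3E)-2-hydroxy-4-[(2S,3S)-3-methyloxolan-2-yl]pent-3-en-2-yl}-7-methyl-7,8-dihydro-6H-isochromen-6-one (target)
Conditions: HClO4 (0.1 M, cat.), THF–H2O, 0 °C to rt
Reagents that add atoms: water, O
Why: Acid-catalysed epoxide hydrolysis opens the protonated oxirane at C8, which is allylic to the C1=C8a enol ether and β to the C6 ketone whereas C7 is α to that ketone, and water enters anti in a borderline SN2 event, so C8 is inverted, the C7–O bond is kept and the trans (7S,8R) diol results, while the same dilute acid cleaves the Si–O bond (not the C1'–O bond) of the triethylsilyl ether.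

Compound list
1 | 2,5-dimethylphenol | Cc1ccc(C)c(O)c1 | starting material
2 | 4-methoxy-2,5-dimethylphenol | COc1cc(C)c(O)cc1C | intermediate
3 | 4,4-dimethoxy-2,5-dimethylcyclohexa-2,5-dien-1-one | COC1(OC)C=C(C)C(=O)C=C1C | intermediate
4 | tert-butyl hydroperoxide | CC(C)(C)OO | starting material
5 | (2S,3R)-2,3-epoxy-4,4-dimethoxy-2,5-dimethylcyclohex-5-en-1-one | CC1=CC(=O)[C@@]2(C)O[C@H]2C1(OC)OC | intermediate
6 | 2,3-epoxy-4,4-dimethoxy-2,5-dimethylcyclohex-5-en-1-ol, oxirane as in 5, C6 epimer mixture | CC1=CC(O)[C@@]2(C)O[C@H]2C1(OC)OC | intermediate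
7 | tert-butyldimethylsilyl ether of 6 | CC1=CC(O[Si](C)(C)C(C)(C)C)[C@@]2(C)O[C@H]2C1(OC)OC | intermediate
8 | 4-(tert-butyldimethylsilyloxy)-5,6-epoxy-2,5-dimethylcyclohex-2-en-1-one, oxirane as in 5 | CC1=CC(O[Si](C)(C)C(C)(C)C)[C@@]2(C)O[C@H]2C1=O | intermediate
9 | (methoxymethyl)triphenylphosphonium chloride | COC[P+](c1ccccc1)(c1ccccc1)c1ccccc1.[Cl-] | starting material
10 | C8a methoxymethylidene derivative of 8, E/Z mixture | CC1=CC(O[Si](C)(C)C(C)(C)C)[C@@]2(C)O[C@H]2C1=COC | intermediate
11 | C6 alcohol obtained from 10 | CC1=CC(O)[C@@]2(C)O[C@H]2C1=COC | intermediate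
12 | (2S,3S)-2,3-epoxy-4-(methoxymethylidene)-2,5-dimethylcyclohex-5-en-1-one, E/Z mixture | CC1=CC(=O)[C@@]2(C)O[C@H]2C1=COC | intermediate
13 | methyl pyruvate | COC(=O)C(C)=O | starting material
14 | propyne | CC#C | starting material
15 | methyl (2S)-2-hydroxy-2-methylpent-3-ynoate | CC#C[C@](C)(O)C(=O)OC | intermediate
16 | methyl (2S)-2-methyl-2-(triethylsilyloxy)pent-3-ynoate | CC#C[C@](C)(O[Si](CC)(CC)CC)C(=O)OC | intermediate
17 | (E)-alkenyl(chloro)zirconocene from 16, Zr on C3' | C/C([Zr](Cl)(C1C=CC=C1)C1C=CC=C1)=C\[C@](C)(O[Si](CC)(CC)CC)C(=O)OC | intermediate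
18 | methyl (2S,3E)-4-iodo-2-methyl-2-(triethylsilyloxy)pent-3-enoate | C/C(I)=C\[C@](C)(O[Si](CC)(CC)CC)C(=O)OC | intermediate
19 | carbon monoxide | [C-]#[O+] | starting material
20 | methyl (2S,3E)-2,4-dimethyl-5-oxo-2-(triethylsilyloxy)pent-3-enoate | C/C(C=O)=C\[C@](C)(O[Si](CC)(CC)CC)C(=O)OC | intermediate
21 | (E)-crotylboronic acid pinacol ester | C/C=C/CB1OC(C)(C)C(C)(C)O1 | starting material
22 | O-pinacolboryl derivative of 23 | C/C(=C\[C@](C)(O[Si](CC)(CC)CC)C(=O)OC)[C@@H](OB1OC(C)(C)C(C)(C)O1)[C@@H](C)C=C | intermediate
23 | methyl (2S,3E,5S,6S)-5-hydroxy-2,4,6-trimethyl-2-(triethylsilyloxy)octa-3,7-dienoate | C/C(=C\[C@](C)(O[Si](CC)(CC)CC)C(=O)OC)[C@@H](O)[C@@H](C)C=C | intermediate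
24 | O,C-bis(9-borabicyclononyl) adduct of 23 | C/C(=C\[C@](C)(O[Si](CC)(CC)CC)C(=O)OC)[C@@H](OB1C2CCCC1CCC2)[C@@H](C)CCB1C2CCCC1CCC2 | intermediate
25 | methyl (2S,3E,5S,6S)-5,8-dihydroxy-2,4,6-trimethyl-2-(triethylsilyloxy)oct-3-enoate | C/C(=C\[C@](C)(O[Si](CC)(CC)CC)C(=O)OC)[C@@H](O)[C@@H](C)CCO | intermediate
26 | primary (C5'') tosylate of 25 | C/C(=C\[C@](C)(O[Si](CC)(CC)CC)C(=O)OC)[C@@H](O)[C@@H](C)CCOS(=O)(=O)c1ccc(C)cc1 | intermediate
27 | methyl (2S,3E)-2-methyl-4-[(2S,3S)-3-methyloxolan-2-yl]-2-(triethylsilyloxy)pent-3-enoate | C/C(=C\[C@](C)(O[Si](CC)(CC)CC)C(=O)OC)[C@H]1OCC[C@@H]1C | intermediate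
28 | lithium trienolate of 12 (C4 deprotonated) | [Li+].C=C1C=C([O-])[C@@]2(C)O[C@H]2C1=COC | intermediate
29 | C4-acylated open-chain vinylogous diketone | C/C(=C\[C@](C)(O[Si](CC)(CC)CC)C(=O)CC1=CC(=O)[C@@]2(C)O[C@H]2C1=COC)[C@H]1OCC[C@@H]1C | intermediate
30 | (7S,8S)-7,8-epoxy-7-methyl-3-{(2S,3E)-4-[(2S,3S)-3-methyloxolan-2-yl]-2-(triethylsilyloxy)pent-3-en-2-yl}-7,8-dihydro-6H-isochromen-6-one | C/C(=C\[C@](C)(O[Si](CC)(CC)CC)C1=CC2=CC(=O)[C@@]3(C)O[C@H]3C2=CO1)[C@H]1OCC[C@@H]1C | intermediate
31 | (7S,8R)-7,8-dihydroxy-3-{(2S,3E)-2-hydroxy-4-[(2S,3S)-3-methyloxolan-2-yl]pent-3-en-2-yl}-7-methyl-7,8-dihydro-6H-isochromen-6-one | C/C(=C\[C@](C)(O)C1=CC2=CC(=O)[C@@](C)(O)[C@H](O)C2=CO1)[C@H]1OCC[C@@H]1C | target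

Total step count: 17. Longest linear sequence: 10 steps (steps 1–8, 16, 17). The side-chain branch (steps 9–15) joins at step 16.

Steps most likely to fail

1. Step 16. Acylation may run through C5 or through the enolate oxygen. Acyl transfer may also fail altogether, because the ester carbonyl is flanked by a quaternary carbon. The fallback uses known reaction types only, sets out from 27 and 12 and returns at 30. Ester 27 is reduced with i-Bu2AlH (CH2Cl2, −78 °C) to (2S,3E)-2-methyl-4-[(2S,3S)-3-methyloxolan-2-yl]-2-(triethylsilyloxy)pent-3-enal F1, a far better electrophile that cannot enolise. Trienolate 28 is made as before, F1 is added and the mixture is warmed. The reversible aldolate at C5 then reverts, while the C4 aldolate is drained by attack of its alkoxide on C1 and loss of methoxide. This is the thermodynamic vinylogous aldol–cyclisation known from dihydropyranone syntheses with senecioate dienolates, and it gives the 3,4-dihydro analogue of 30 F2 as a C3 epimer mixture. LiN(SiMe3)2 with Me3SiCl present from the start gives the C6 trimethylsilyl trienol ether of the dihydro compound F3. Saegusa–Ito dehydrogenation with Pd(OAc)2 in MeCN then introduces C3=C4, erases the C3 centre and gives 30.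

2. Step 2. Facial discrimination by the ion pair may be low, or peroxide addition to the α-methyl enone may be slow, so that recrystallisation does not reach enantiopure 5. The fallback sets out from 3 and returns at 8; it forms the same bonds under auxiliary control in place of catalyst control. Transketalisation of 3 with (2R,4R)-pentane-2,4-diol (PPTS, toluene, methanol removed) gives the C2-symmetric spiroketal dienone F4, whose enone faces are diastereotopic. Achiral Weitz–Scheffer epoxidation (t-BuOOH, DBU, CH2Cl2) gives two separable diastereomers, of which the spiroketal epoxide with the oxirane configured as in 5 F5 is kept; the antipodal diol is used if it favours this isomer. Luche reduction gives the spiroketal epoxy alcohol F6 and silylation gives the spiroketal silyl ether F7. Aqueous acid hydrolysis then releases the diol and gives 8.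

3. Step 17. Ionisation to a free allyl-oxocarbenium ion may cost the anti course at C8. Water may be captured at C1, or acid may ionise the tertiary bis-allylic C1' position once the silyl group is gone. The fallback sets out from 30 and returns at 31; it uses nucleophilic opening in a buffered medium in place of acid hydrolysis. CsOAc in AcOH–THF opens the oxirane at C8 by direct SN2 displacement to the trans 8-acetoxy-7-hydroxy triethylsilyl ether F8. K2CO3 in MeOH removes the acetate to give the 7,8-diol triethylsilyl ether F9. Bu4NF buffered with AcOH then frees the C1' hydroxyl and gives 31.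

Further compounds
F1 | step 16 | (2S,3E)-2-methyl-4-[(2S,3S)-3-methyloxolan-2-yl]-2-(triethylsilyloxy)pent-3-enal | C/C(=C\[C@](C)(O[Si](CC)(CC)CC)C=O)[C@H]1OCC[C@@H]1C
F2 | step 16 | 3,4-dihydro analogue of 30, C3 epimer mixture | C/C(=C\[C@](C)(O[Si](CC)(CC)CC)C1CC2=CC(=O)[C@@]3(C)O[C@H]3C2=CO1)[C@H]1OCC[C@@H]1C
F3 | step 16 | C6 trimethylsilyl trienol ether of the dihydro compound | C/C(=C\[C@](C)(O[Si](CC)(CC)CC)C1C=C2C=C(O[Si](C)(C)C)[C@@]3(C)O[C@H]3C2=CO1)[C@H]1OCC[C@@H]1C
F4 | step 2 | C2-symmetric spiroketal dienone from 3 and (2R,4R)-pentane-2,4-diol | CC1=CC(=O)C(C)=CC12O[C@H](C)C[C@@H](C)O2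
F5 | step 2 | spiroketal epoxide with the oxirane configured as in 5 | CC1=CC(=O)[C@@]2(C)O[C@H]2C13O[C@H](C)C[C@@H](C)O3
F6 | step 2 | spiroketal epoxy alcohol, C6 epimer mixture | CC1=CC(O)[C@@]2(C)O[C@H]2C13O[C@H](C)C[C@@H](C)O3
F7 | step 2 | spiroketal silyl ether | CC1=CC(O[Si](C)(C)C(C)(C)C)[C@@]2(C)O[C@H]2C13O[C@H](C)C[C@@H](C)O3
F8 | step 17 | trans 8-acetoxy-7-hydroxy triethylsilyl ether | C/C(=C\[C@](C)(O[Si](CC)(CC)CC)C1=CC2=CC(=O)[C@@](C)(O)[C@H](OC(C)=O)C2=CO1)[C@H]1OCC[C@@H]1C
F9 | step 17 | 7,8-diol triethylsilyl ether | C/C(=C\[C@](C)(O[Si](CC)(CC)CC)C1=CC2=CC(=O)[C@@](C)(O)[C@H](O)C2=CO1)[C@H]1OCC[C@@H]1C
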